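**Retrosynthetic overview**
1. Torilin ⇐ two late acylations of diol 11 (angelate on the secondary C8–OH, acetate on the tertiary C11–OH).
2. 11 ⇐ E1cB opening of the C5–O–C8 ether bridge of tricyclic ketone 10; the bridge stores the C8 oxygen and masks the C4=C5 enone.
3. 10 ⇐ oxa-bridged dienone 6 by three exo-face events on the rigid bicycle (C7 hydroalkenylation, hydration, C1 hydrogenation); the C10 methyl is set thermodynamically.
4. 6 ⇐ dearomative intramolecular (4+3) cycloaddition of the furan in 5 with a tethered 2-methylallyl cation; the seven- and five-membered carbocycles form together, and chirality is relayed from a sacrificial α-stereocentre.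
5. 5 ⇐ furan + 3-bromobutan-2-one + methacrolein.

Assumption: atom labels use guaiane numbering (C1–C5 cyclopentenone with C3=O and C4–Me; seven-membered ring C5–C10 plus C1; C8 carries O; C7 carries C11); the target is (1R,7S,8R,10S). The sense of the C4→bridgehead relay is predicted from an A1,3 model (R gives 8R); if experiment shows the opposite, the enantiomeric ligand is used in step 1.

**Step 1**
Reactants: 1 furan; 2 3-bromobutan-2-one (racemic)
Product: 3 (R)-3-(furan-2-yl)butan-2-one
Conditions: 1, n-BuLi, THF, 0 °C; ZnI2; then 2, NiCl2·glyme (5 mol %), chiral i-Pr-pybox (enantiomer giving R), DME/THF, −30 °C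
Reagents that add atoms: none (all atoms from 1 and 2)
Why: Stereoconvergent Ni/pybox Negishi α-arylation of a racemic secondary α-bromoketone sets the sacrificial stereocentre (guaiane C4) as R under ligand control, without enolate conditions that would racemise an α-furyl ketone.

**Step 2**
Reactants: 3; 4 methacrolein
Product: 5 (6R)-6-(furan-2-yl)-3-hydroxy-2-methylhept-1-en-5-one (C3 epimers)
Conditions: n-Bu2BOTf, i-Pr2NEt, CH2Cl2, −78 °C; then 4, −78 → −20 °C; pH 7 buffer/MeOH work-up
Reagents that add atoms: none (all atoms from 3 and 4)
Why: Kinetic boron enolisation takes place at the unhindered CH3 rather than the tertiary α-furyl C–H, so the boron aldol adds 1,2 to methacrolein with the R centre untouched; the new carbinol is an inconsequential epimer mixture because it is ionised in step 3.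

**Step 3 (key step)**
Reactants: 5
Product: 6 (1S,6S,8R)-2,6-dimethyl-11-oxatricyclo[6.2.1.0^1,5]undeca-4,9-dien-3-one (C2 epimers; C2 = guaiane C4)
Conditions: Tf2NH (10 mol %), HFIP/CH2Cl2 (1:4), −40 → 23 °C; then NaOMe (0.2 equiv), MeOH, 23 °C
Reagents that add atoms: none
Why: Proposed new method: acid ionisation of the allylic alcohol in HFIP gives a 1-alkyl-2-methylallyl cation that is captured across C2/C5 of the tethered furan in a dearomative intramolecular (4+3) cycloaddition (closest known type: intramolecular (4+3) cycloadditions of simple allyl cations with furans through three-atom tethers, and dehydrative cation generation in HFIP); the tether must reach the attacked furan face from C4 and A1,3 strain keeps the C4 methyl on the furan-oxygen side rather than against the furan C3–H, so the R centre dictates the (1S,8R) bridgeheads; the tertiary C10 cation then loses a proton, acid moves the olefin into conjugation with the ketone (erasing C1), and methoxide equilibrates C10 through the dienolate to the exo (equatorial, syn to the oxygen bridge) methyl.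

**Step 4**
Reactants: 6; 7 2-bromopropene
Product: 8 (1S,6S,8R,9R)-2,6-dimethyl-9-(prop-1-en-2-yl)-11-oxatricyclo[6.2.1.0^1,5]undec-4-en-3-one (C2 epimers)
Conditions: Pd(OAc)2 (5 mol %), PPh3, HCO2H, Et3N, DMF, 60 °C
Reagents that add atoms: none beyond reactant 7 (formate supplies H only)
Why: Reductive Heck hydroalkenylation: syn carbopalladation of the strained C6=C7 bond from the exo (oxygen-bridge) face places the alkenyl group on C7, the carbon remote from the quaternary bridgehead, and formate reduces the alkyl–Pd (no syn β-H), so the C3 unit ends cis to the bridging oxygen.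

**Step 5**
Reactants: 8
Product: 9 (1S,6S,8R,9S)-9-(2-hydroxypropan-2-yl)-2,6-dimethyl-11-oxatricyclo[6.2.1.0^1,5]undec-4-en-3-one (C2 epimers)
Conditions: Co(acac)2 (20 mol %), PhSiH3, O2 (1 atm), i-PrOH/THF, 0 → 23 °C; Na2S2O3 work-up
Reagents that add atoms: dioxygen, O=O
Why: Mukaiyama hydration (Co–H hydrogen-atom transfer, Markovnikov) converts only the 1,1-disubstituted isopropenyl group into the tertiary alcohol, the hindered β,β-disubstituted enone being a poor acceptor; no stereocentre is formed.

**Step 6**
Reactants: 9
Product: 10 (1R,5R,6S,8R,9S)-9-(2-hydroxypropan-2-yl)-2,6-dimethyl-11-oxatricyclo[6.2.1.0^1,5]undecan-3-one (C2 epimers)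
Conditions: H2 (1 atm), 10% Pd/C, EtOAc, 23 °C
Reagents that add atoms: none
Why: Heterogeneous hydrogenation of the enone C=C from the exo face (the side of the one-atom oxygen bridge, away from the two-carbon bridge) puts H1 syn to the bridging oxygen and therefore cis to the C10 methyl.

**Step 7**
Reactants: 10
Product: 11 (5S,6R,8S,8aR)-6-hydroxy-5-(2-hydroxypropan-2-yl)-3,8-dimethyl-4,5,6,7,8,8a-hexahydro-1H-azulen-2-one
Conditions: DBU, CH2Cl2, 0 → 23 °C
Reagents that add atoms: none
Why: E1cB (retro-oxa-Michael) elimination: the C4 enolate expels the bridgehead alkoxide, which opens the ether bridge to the tetrasubstituted cyclopentenone and releases C8–OH with its configuration intact; the C4 stereocentre is erased and C1, C7 and C10 are untouched.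

**Step 8**
Reactants: 11; 12 angelic acid
Product: 13 the 8-O-angelate of 11 (11-deacetyltorilin)
Conditions: 12, 2,4,6-trichlorobenzoyl chloride, Et3N, toluene, 23 °C; then 11, toluene, 75 °C
Reagents that add atoms: none beyond reactant 12
Why: Yamaguchi-type mixed-anhydride esterification without a nucleophilic catalyst acylates the secondary C8–OH in preference to the tertiary carbinol and keeps the (Z)-olefin of the angelate.

**Step 9**
Reactants: 13
Product: 14 torilin
Conditions: Ac2O, Sc(OTf)3 (5 mol %), MeCN, −20 °C
Reagents that add atoms: acetic anhydride, CC(=O)OC(C)=O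
Why: Lewis-acid-catalysed acetylation of the hindered tertiary alcohol at low temperature, conditions that neither isomerise the angelate nor epimerise the γ-position C1.

**Compound list**
1 | furan | c1ccoc1 | starting material
2 | 3-bromobutan-2-one (racemic) | CC(Br)C(C)=O | starting material
3 | (R)-3-(furan-2-yl)butan-2-one | CC(=O)[C@H](C)c1ccco1 | intermediate
4 | methacrolein | CC(=C)C=O | starting material
5 | (6R)-6-(furan-2-yl)-3-hydroxy-2-methylhept-1-en-5-one, C3 epimers | CC(=C)C(O)CC(=O)[C@H](C)c1ccco1 | intermediate
6 | (1S,6S,8R)-2,6-dimethyl-11-oxatricyclo[6.2.1.0^1,5]undeca-4,9-dien-3-one, C2 epimers (centre erased in step 7) | CC1C(=O)C=C2[C@@H](C)C[C@@H]3C=C[C@]12O3 | intermediate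
7 | 2-bromopropene | CC(Br)=C | starting material
8 | (1S,6S,8R,9R)-2,6-dimethyl-9-(prop-1-en-2-yl)-11-oxatricyclo[6.2.1.0^1,5]undec-4-en-3-one, C2 epimers | CC1C(=O)C=C2[C@@H](C)C[C@@H]3[C@@H](C(C)=C)C[C@]12O3 | intermediate
9 | (1S,6S,8R,9S)-9-(2-hydroxypropan-2-yl)-2,6-dimethyl-11-oxatricyclo[6.2.1.0^1,5]undec-4-en-3-one, C2 epimers | CC1C(=O)C=C2[C@@H](C)C[C@@H]3[C@@H](C(C)(C)O)C[C@]12O3 | intermediate
10 | (1R,5R,6S,8R,9S)-9-(2-hydroxypropan-2-yl)-2,6-dimethyl-11-oxatricyclo[6.2.1.0^1,5]undecan-3-one, C2 epimers | CC1C(=O)C[C@@H]2[C@@H](C)C[C@@H]3[C@@H](C(C)(C)O)C[C@]12O3 | intermediate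
11 | (5S,6R,8S,8aR)-6-hydroxy-5-(2-hydroxypropan-2-yl)-3,8-dimethyl-4,5,6,7,8,8a-hexahydro-1H-azulen-2-one | O[C@@H]1C[C@H](C)[C@H]2CC(=O)C(C)=C2C[C@@H]1C(C)(C)O | intermediate
12 | angelic acid, (Z)-2-methylbut-2-enoic acid | C/C=C(/C)C(O)=O | starting material
13 | [(5S,6R,8S,8aR)-5-(2-hydroxypropan-2-yl)-3,8-dimethyl-2-oxo-4,5,6,7,8,8a-hexahydro-1H-azulen-6-yl] (Z)-2-methylbut-2-enoate | C/C=C(/C)C(=O)O[C@@H]1C[C@H](C)[C@H]2CC(=O)C(C)=C2C[C@@H]1C(C)(C)O | intermediate
14 | torilin | C/C=C(/C)C(=O)O[C@@H]1C[C@H](C)[C@H]2CC(=O)C(C)=C2C[C@@H]1C(C)(C)OC(C)=O | target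

**Totals**
Total steps: 9. Longest linear sequence: 9 (fully linear; all side components are commercial). Steps 6 and 7 can be telescoped.

**Three steps most likely to fail, with fallbacks**
1. Step 3. Risks: acid dehydration of the β-hydroxy ketone to the dienone, Friedel–Crafts closure at furan C3, or incomplete facial relay. Fallback: build the same oxa-bridged enone by an oxidopyrylium (5+2) route. This means Achmatowicz oxidation of the 3-methylfurfural/butanone aldol carbinol, a chiral amine/thiourea-catalysed (5+2) with a vinyl partner, then intramolecular aldol condensation of the side-chain methyl ketone onto the pyranone carbonyl.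
2. Step 4. Risks: wrong regiochemistry (C6 versus C7) or β-alkoxide elimination of the C6–Pd intermediate. Fallback: use ring-opening on purpose. Pd-catalysed syn ring-opening of 6 with diisopropenylzinc installs the C7 isopropenyl group cis to the liberated C8–OH and opens the bridge in one operation; C1 is then set by conjugate (1,6) reduction of the resulting linear dienone and base equilibration to the C4=C5 enone.
3. Step 2. Risks: enolisation toward the acidic α-furyl C–H, which would erode ee or regiochemistry and break the chirality relay. Fallback: avoid ketone enolate chemistry by making 5 through a Fukuyama ketone synthesis, coupling the thioester of (R)-2-(furan-2-yl)propanoic acid with the β-silyloxyalkylzinc reagent CH2=C(CH3)CH(OTBS)CH2ZnI under Pd catalysis, then desilylating.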